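## Structural features

Compound 36 is a linear hexamer of benzene rings A to F joined only by five diaryl ether oxygens (A1–O–B1, B4–O–C1, C2–O–D1, D4–O–E1, E2–O–F1). It has no carbon–carbon bond between rings and no stereocentre, so no stereocentres stand next to each other and the problem is purely constitutional. Ring A is a 2,4,6-trihydroxyphenyl end group and rings B and D are para-linked units with hydroxyls at positions 3 and 5. Rings C and E each carry two neighbouring aryloxy groups (positions 1 and 2) beside a pyrogallol triad (positions 3 to 5) and one hydrogen (position 6), and ring F is a 3,4,5-trihydroxyphenyl end group; there are sixteen free phenolic hydroxyls in all. The free polyphenol is the fragile part: the pyrogallol units of rings C, E and F and the hydroquinone-type rings B and D are oxidised by air, above all in base, so the hydroxyls must stay masked until the last operation. The real difficulty lies in the ether bonds: A1, B4, C2, D4 and E2 are each flanked by two ortho oxygen substituents, and rings C and E need two ether bonds on adjacent carbons of a very electron-rich ring. A second difficulty is positional, because C1 and C2 differ only in their outer neighbour (hydrogen on C6 against oxygen on C3). The key step exploits this ring C pattern: in the C4,C5 o-quinone, C1 is the β-carbon of the enone C5(=O)–C6=C1 and C2 the β-carbon of the enone C4(=O)–C3=C2, so leaving groups there can be exchanged for phenoxides by addition–elimination and reduction restores the catechol.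

## Logic of the disconnections

36 ⇒ 34 (through 35). Cut: the fourteen benzylic C–O bonds, together with the two hydrogens of the C4/C5 catechol. Reason: all sixteen hydroxyls are released in one neutral, reductive operation with no base present. Gain: 34 is non-polar, chromatographable and carries no free phenol. Demand: the hydrogenation must reduce the quinone first and then complete fourteen hydrogenolyses without touching the five diaryl ethers.

34 ⇒ 11 + 32 + 25. Cut: the O–C1 bond of the B–C ether and the O–C2 bond of the C–D ether. Reason: these are the two most crowded bonds on the most electron-rich ring, and a central cut gives fragments of two, one and three rings. Gain: maximum convergence, and ring C enters in its electrophilic oxidation state, so no metal is needed for its ethers. Demand: the first phenoxide (from 11) must go to C1 only, the second (from 25) to C2, and two-electron addition must outrun electron transfer.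

32 ⇒ 31 ⇒ 30 ⇒ 29 ⇒ 27 ⇒ 26. Cut: the C4/C5 oxidation level, two acetal C–O bonds, the benzylic C–O bond on the C3 oxygen, and the C3–O bond itself. Reason: 26 already holds both bromines in the 1,2-relation para to the catechol oxygens, so no bromination has to be steered; the third oxygen is placed by metalation between an acetal oxygen and a bromine, the only kind of ring hydrogen 27 has. Gain: the substitution pattern of 32 is fixed by construction. Demand: the aryl anion next to bromine must be trapped before it loses bromide.

11 ⇒ 9 (through 10) ⇒ 5 + 8; 5 ⇒ 3 (through 4) ⇒ 1 + 2; 8 ⇒ 6 + 7. Cut: the B4 C–O bond back to a formyl C–C bond, then the O–B1 bond. Reason: the formyl group para to B1 activates the bromide of 8 for ether formation and then becomes the B4 hydroxyl, so no protecting group is needed on that oxygen. Gain: 5 and 8 are one-ring pieces made in two steps and one step. Demand: the hindered, oxidisable phenoxide of 5 must couple at an unhindered bromide, and peracid must convert each aldehyde without attacking the electron-rich rings.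

25 ⇒ 23 (through 24) ⇒ 19 + 22; 22 ⇒ 21 ⇒ 20. Cut: the D1 C–O bond back to formyl, then the O–D4 bond. Reason: the formyl group para to D4 activates the doubly flanked bromide of 22 and afterwards delivers the unhindered D1 hydroxyl that the key step needs. Gain: the trimer is reduced to a dimer and a one-ring bromide. Demand: a copper-mediated ether coupling at a carbon between two benzyloxy groups.

19 ⇒ 17 (through 18) ⇒ 15 + 16; 15 (through 14) and 16 ⇒ 13 ⇒ 12 + 2. Cut: the E1 C–O bond back to formyl, then the O–E2 bond. Reason: the formyl group of 16 sits ortho to the E2 bromide and activates it, then becomes the E1 hydroxyl; both partners come from 13 in one step each. Gain: rings E and F share one precursor. Demand: monobromination of 13 at one of two equivalent positions and a clean aryl migration in each oxidation.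

## Other disconnections considered

Alternative 1: The cut is through two C–C bonds of ring C (C1–C2 and C5–C6), so that ring C is built from the four carbons of dibenzyl squarate A2 and the two vinyl carbons of the 1-(aryloxy)vinyl stannane A3 derived from the B4 oxygen of 11. In the forward step, tin–lithium exchange on A3 and 1,2-addition to a carbonyl of A2 would form C1–C2; heating in xylene would open the hydroxycyclobutenone to a dienylketene, which would close at C5–C6 and tautomerise to the hydroquinone A1 (free C2 and C5 hydroxyls, benzyl ethers at C3 and C4).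
- In its favour: the oxygen pattern of ring C is fixed by connectivity and not by relative reactivity, the step is thermal and free of electron-transfer risk, and this ring expansion is an established reaction class. On precedent and on regiochemical certainty it is the better of the two.
- Against it here: A1 holds only rings A to C. The C2 hydroxyl, lying between an aryloxy and a benzyloxy group, would still have to be arylated by ring D after selective benzylation of the less hindered C5 hydroxyl, and that requires a D1 bromide of the D-to-F trimer in place of 25. A3 needs vinylation and α-stannylation of the hindered phenol 11, and A1 is an air-sensitive hydroquinone.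
- Comparison: on structure the chosen plan forms both ring C ethers and joins all six rings in one operation, whereas A1 is a trimer. On mechanism the alternative is safer. On step economy it needs about four steps from 11 to A1 and at least three more afterwards, against one step after the key step in the chosen plan. The protecting-group scheme and final hydrogenolysis are equal.

Alternative 2: The cut is the A1–A2 bond, with ring A made last from the chain of the keto ester A5, whose aryloxy group is the complete B-to-F pentamer. In the forward step Mg(OMe)2 would form the enolate at the aryloxymethyl carbon, which would attack the ester carbon; loss of methanol and enolisation would give A4 (free A2 and A6 hydroxyls, fourteen benzyl ethers).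
- In its favour: the most hindered and most oxidisable phenol of the chosen route (5) and its copper coupling are avoided, because the A1–O bond would be a simple alkylation of a phenol with an α-halo ketone. A4 needs only hydrogenolysis, so after the key step it is the equal of the chosen plan, and it has no quinone to reduce.
- Against it here: it leaves rings C and E, the true difficulty, to other chemistry, since the pentamer must already contain both crowded ring C ethers. The ring-forming step then stands at the end of the longest linear sequence. The enolate required is the less acidic one: the methylene between ketone and enol ether would be deprotonated first, and oxygen attack on the ester to a pyranone is the usual side path of such dioxo esters. Only the E enol ether can cyclise.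
- Comparison: on structure it solves ring A, which costs two steps from 1 in the chosen plan, and not ring C. On mechanism it is free of redox risk, which is better, but has its own chemoselectivity problem. On step economy it adds three to four linear steps on a pentamer, against a convergent union.

Alternative 3: The cut is through both ether bonds of ring E (O–E1 and O–E2). In the forward step the cationic complex A7 (cyclopentadienyl, divalent ruthenium, 4,5-dichloro-1,2,3-trimethoxybenzene, hexafluorophosphate) would react first with the D4 phenoxide of the tetramer A8 at E1 and then with the phenoxide of 15 at E2 to give A6; photolysis in acetonitrile would free the arene.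
- In its favour: it uses the same three-component logic, and substitution of chlorides on such cationic arene complexes by phenoxides is established, also for two neighbouring chlorides. It runs by a two-electron pathway under mild conditions. On precedent and on freedom from electron transfer it is the better plan.
- Against it here: A8 contains ring C with both crowded ethers, so the central problem must be solved separately. The two chlorides of A7 are activated alike by the metal, so site order would rest on sterics alone, whereas in 32 the two carbons belong to electronically different enones; in principle this favours the chosen plan, though it is untested. Ring E must carry methyl ethers so that the metal binds the right ring, and their cleavage needs boron tribromide-type conditions, harsher than hydrogenolysis. Ruthenium is stoichiometric.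
- Comparison: convergence is about equal, and the central cut of the chosen plan is better balanced. On mechanism the alternative is safer. On step economy it needs at least three steps after the key step (decomplexation, two kinds of deprotection) against one.

Key step: step 20

Remark 1: 36 has no stereocentre, so the SMILES of the route carry no stereodescriptors.
Remark 2: electrophilic dibromination of 3-(benzyloxy)benzene-1,2-diol is expected to send bromine to position 6 (para to the benzyloxy group) in competition with position 5, so the 4,5-dibromo pattern of 32 is taken from 26 and not from a bromination.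
Remark 3: 1, 6, 7, 12, 20 and 26 are taken to be catalogue chemicals; 26 is otherwise one step from catechol and bromine.

## Route

Step 1
Reactants: 1 2,4,6-trihydroxybenzaldehyde; 2 benzyl bromide
Product: 3 2,4,6-tris(benzyloxy)benzaldehyde
Conditions: BnBr (3.6 equiv), K2CO3, DMF, 60 °C
Reagents that add atoms: benzyl bromide (2), BrCc1ccccc1
Why: Williamson ether synthesis; the formyl group lowers the nucleophilicity of the ring carbons, so O-alkylation should prevail over C-benzylation, and warming in DMF should overcome the hydrogen bonds of the two ortho hydroxyls.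

Step 2
Reactants: 3 2,4,6-tris(benzyloxy)benzaldehyde
Product: 5 2,4,6-tris(benzyloxy)phenol, via aryl formate 4 (not isolated)
Conditions: mCPBA, CH2Cl2, 0 °C → rt; then K2CO3 (cat.), MeOH, rt, argon
Reagents that add atoms: mCPBA, OOC(=O)c1cccc(Cl)c1
Why: Baeyer–Villiger (Dakin-type) oxidation; the electron-rich aryl group should migrate in the peracid adduct to give formate 4, which is methanolysed to the phenol without touching the benzyl ethers.

Step 3
Reactants: 6 4-bromo-2,6-difluorobenzaldehyde; 7 benzyl alcohol
Product: 8 2,6-bis(benzyloxy)-4-bromobenzaldehyde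
Conditions: BnOH (2.3 equiv), NaH, THF, 0 °C → rt
Reagents that add atoms: benzyl alcohol (7), OCc1ccccc1
Why: Nucleophilic aromatic substitution; both fluorides are ortho to the formyl group and should be displaced far faster than the para bromide, and the alkoxide is added cold to keep hydride transfer to the aldehyde in check.

Step 4
Reactants: 5 2,4,6-tris(benzyloxy)phenol; 8 2,6-bis(benzyloxy)-4-bromobenzaldehyde
Product: 9 2,6-bis(benzyloxy)-4-[2,4,6-tris(benzyloxy)phenoxy]benzaldehyde
Conditions: CuI (10 mol %), picolinic acid (20 mol %), K3PO4, DMSO, 90 °C, argon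
Reagents that add atoms: none
Why: Ullmann diaryl ether synthesis forming A1–O–B1; the bromide of 8 is unhindered and activated by the para formyl group, and the picolinic acid/copper system is suited to 2,6-disubstituted phenols such as 5.

Step 5
Reactants: 9 2,6-bis(benzyloxy)-4-[2,4,6-tris(benzyloxy)phenoxy]benzaldehyde
Product: 11 2,6-bis(benzyloxy)-4-[2,4,6-tris(benzyloxy)phenoxy]phenol (dimer AB, free B4 hydroxyl), via aryl formate 10 (not isolated)
Conditions: mCPBA, NaHCO3, CH2Cl2, 0 °C; then K2CO3 (cat.), MeOH–THF, rt, argon
Reagents that add atoms: mCPBA, OOC(=O)c1cccc(Cl)c1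
Why: Baeyer–Villiger oxidation; an aldehyde flanked by two alkoxy groups and para to an aryloxy group should migrate its aryl group readily, and the formyl group that activated step 4 thereby becomes the B4 hydroxyl.

Step 6
Reactants: 12 3,4,5-trihydroxybenzaldehyde; 2 benzyl bromide
Product: 13 3,4,5-tris(benzyloxy)benzaldehyde
Conditions: BnBr (3.5 equiv), K2CO3, DMF, 50 °C
Reagents that add atoms: benzyl bromide (2), BrCc1ccccc1
Why: Williamson ether synthesis on three unchelated phenols of a deactivated ring; no C-alkylation is expected.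

Step 7
Reactants: 13 3,4,5-tris(benzyloxy)benzaldehyde
Product: 15 3,4,5-tris(benzyloxy)phenol, via aryl formate 14 (not isolated)
Conditions: mCPBA, CH2Cl2, 0 °C → rt; then K2CO3 (cat.), MeOH, rt
Reagents that add atoms: mCPBA, OOC(=O)c1cccc(Cl)c1
Why: Baeyer–Villiger oxidation; the para benzyloxy group supports aryl migration, and methanolysis of formate 14 gives the ring F phenol.

Step 8
Reactants: 13 3,4,5-tris(benzyloxy)benzaldehyde
Product: 16 3,4,5-tris(benzyloxy)-2-bromobenzaldehyde
Conditions: NBS (1.05 equiv), DMF, rt, dark
Reagents that add atoms: N-bromosuccinimide, O=C1CCC(=O)N1Br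
Why: Electrophilic aromatic bromination; positions 2 and 6 of 13 are equivalent and each is ortho to one benzyloxy group and para to another, so one equivalent should give a single monobromide, and ionic conditions in the dark avoid benzylic bromination.

Step 9
Reactants: 15 3,4,5-tris(benzyloxy)phenol; 16 3,4,5-tris(benzyloxy)-2-bromobenzaldehyde
Product: 17 3,4,5-tris(benzyloxy)-2-[3,4,5-tris(benzyloxy)phenoxy]benzaldehyde
Conditions: CuI (20 mol %), N,N-dimethylglycine hydrochloride (40 mol %), Cs2CO3, 1,4-dioxane, 100 °C, argon
Reagents that add atoms: none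
Why: Ullmann diaryl ether synthesis forming E2–O–F1; the bromide is activated by the ortho formyl group and the phenol 15 is unhindered, the favourable pairing for this crowded position.

Step 10
Reactants: 17 3,4,5-tris(benzyloxy)-2-[3,4,5-tris(benzyloxy)phenoxy]benzaldehyde
Product: 19 3,4,5-tris(benzyloxy)-2-[3,4,5-tris(benzyloxy)phenoxy]phenol (dimer EF, free E1 hydroxyl), via aryl formate 18 (not isolated)
Conditions: mCPBA, NaHCO3, CH2Cl2, 0 °C → rt; then K2CO3 (cat.), MeOH–THF, rt
Reagents that add atoms: mCPBA, OOC(=O)c1cccc(Cl)c1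
Why: Baeyer–Villiger oxidation; the ortho aryloxy and para benzyloxy groups favour aryl migration, so the formyl group becomes the E1 hydroxyl.

Step 11
Reactants: 20 4-bromo-3,5-dimethoxybenzaldehyde
Product: 21 4-bromo-3,5-dihydroxybenzaldehyde
Conditions: BBr3 (3 equiv), CH2Cl2, −78 °C → rt; then H2O
Reagents that add atoms: none
Why: Lewis-acid cleavage of aryl methyl ethers; the aldehyde is complexed during the reaction and recovered on aqueous work-up, and the aryl bromide is inert.

Step 12
Reactants: 21 4-bromo-3,5-dihydroxybenzaldehyde; 2 benzyl bromide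
Product: 22 3,5-bis(benzyloxy)-4-bromobenzaldehyde
Conditions: BnBr (2.4 equiv), K2CO3, DMF, 50 °C
Reagents that add atoms: benzyl bromide (2), BrCc1ccccc1
Why: Williamson ether synthesis on two equivalent phenols.

Step 13
Reactants: 19 3,4,5-tris(benzyloxy)-2-[3,4,5-tris(benzyloxy)phenoxy]phenol; 22 3,5-bis(benzyloxy)-4-bromobenzaldehyde
Product: 23 3,5-bis(benzyloxy)-4-{3,4,5-tris(benzyloxy)-2-[3,4,5-tris(benzyloxy)phenoxy]phenoxy}benzaldehyde
Conditions: CuCl (50 mol %), 2,2,6,6-tetramethylheptane-3,5-dione (25 mol %), Cs2CO3, NMP, 120 °C, argon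
Reagents that add atoms: none
Why: Ullmann diaryl ether synthesis forming D4–O–E1; the para formyl group activates the bromide between the two benzyloxy groups, and the diketone-ligated copper system is the one suited to hindered, electron-rich partners.

Step 14
Reactants: 23 3,5-bis(benzyloxy)-4-{3,4,5-tris(benzyloxy)-2-[3,4,5-tris(benzyloxy)phenoxy]phenoxy}benzaldehyde
Product: 25 3,5-bis(benzyloxy)-4-{3,4,5-tris(benzyloxy)-2-[3,4,5-tris(benzyloxy)phenoxy]phenoxy}phenol (trimer DEF, free D1 hydroxyl), via aryl formate 24 (not isolated)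
Conditions: mCPBA, NaHCO3, CH2Cl2, 0 °C → rt; then K2CO3 (cat.), MeOH–THF, rt
Reagents that add atoms: mCPBA, OOC(=O)c1cccc(Cl)c1
Why: Baeyer–Villiger oxidation of a 3,5-dialkoxy-4-aryloxybenzaldehyde; the para aryloxy group supports aryl migration and the formyl group becomes the unhindered D1 hydroxyl.

Step 15
Reactants: 26 4,5-dibromobenzene-1,2-diol
Product: 27 1,2-dibromo-4,5-bis(methoxymethoxy)benzene
Conditions: MOMCl (2.5 equiv), iPr2NEt, CH2Cl2, 0 °C → rt
Reagents that add atoms: chloromethyl methyl ether, COCCl
Why: Acetal protection of both phenols; the methoxymethyl ethers serve as ortho-directing groups in step 16 and are later removed without affecting a benzyl ether.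

Step 16
Reactants: 27 1,2-dibromo-4,5-bis(methoxymethoxy)benzene
Product: 29 2,3-dibromo-5,6-bis(methoxymethoxy)phenol, via lithium aryl borate 28 (not isolated)
Conditions: LiTMP (from 2,2,6,6-tetramethylpiperidine and n-BuLi), B(OiPr)3, THF, −78 °C; then 30 % H2O2, aq NaOH, 0 °C → rt
Reagents that add atoms: hydrogen peroxide, OO (supplies the phenol oxygen); triisopropyl borate, CC(C)OB(OC(C)C)OC(C)C (its boron and isopropoxy groups are present only in 28)
Why: Directed ortho-metalation with in situ borylation, then oxidation of the C–B bond; the two ring hydrogens of 27 are equivalent and each lies between an acetal oxygen and a bromine, and the hindered amide leaves the borate alone, so the aryllithium is trapped as it forms, before it can lose LiBr.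

Step 17
Reactants: 29 2,3-dibromo-5,6-bis(methoxymethoxy)phenol; 2 benzyl bromide
Product: 30 3-(benzyloxy)-1,2-dibromo-4,5-bis(methoxymethoxy)benzene
Conditions: BnBr (1.3 equiv), K2CO3, DMF, 50 °C
Reagents that add atoms: benzyl bromide (2), BrCc1ccccc1
Why: Williamson ether synthesis on the only free hydroxyl, which places the benzyl group on the oxygen next to bromine (the later C3 oxygen of ring C).

Step 18
Reactants: 30 3-(benzyloxy)-1,2-dibromo-4,5-bis(methoxymethoxy)benzene
Product: 31 3-(benzyloxy)-4,5-dibromobenzene-1,2-diol
Conditions: HCl (cat.), MeOH–THF, 45 °C, argon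
Reagents that add atoms: none
Why: Acid-catalysed acetal exchange with methanol removes both methoxymethyl groups; the benzyl ether and the aryl bromides are inert to dilute acid.

Step 19
Reactants: 31 3-(benzyloxy)-4,5-dibromobenzene-1,2-diol
Product: 32 3-(benzyloxy)-4,5-dibromocyclohexa-3,5-diene-1,2-dione (3-benzyloxy-4,5-dibromo-o-benzoquinone)
Conditions: Ag2O, Na2SO4, Et2O, rt, dark; filtered and used at once
Reagents that add atoms: none
Why: Two-electron oxidation of a catechol to the o-quinone by Ag2O under neutral, anhydrous conditions; the halogen and alkoxy substituents should make the quinone stable enough to be filtered and used directly.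

Step 20
Reactants: 11 2,6-bis(benzyloxy)-4-[2,4,6-tris(benzyloxy)phenoxy]phenol; 32 3-(benzyloxy)-4,5-dibromocyclohexa-3,5-diene-1,2-dione; 25 3,5-bis(benzyloxy)-4-{3,4,5-tris(benzyloxy)-2-[3,4,5-tris(benzyloxy)phenoxy]phenoxy}phenol
Product: 34 3-(benzyloxy)-5-{2,6-bis(benzyloxy)-4-[2,4,6-tris(benzyloxy)phenoxy]phenoxy}-4-(3,5-bis(benzyloxy)-4-{3,4,5-tris(benzyloxy)-2-[3,4,5-tris(benzyloxy)phenoxy]phenoxy}phenoxy)cyclohexa-3,5-diene-1,2-dione (hexamer with ring C as C4,C5 o-quinone, fourteen benzyl ethers), via bromoquinone monoether 33 (not isolated)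
Conditions: 11, NaH, THF, 0 °C, then added dropwise to 32 (1.1 equiv), THF, −78 → −40 °C; then 25 premixed with NaH in THF, −40 → 0 °C; AcOH quench; argon, dark
Reagents that add atoms: none
Why: Proposed new method: each ether bond should form by conjugate addition of a sodium phenoxide to a β-bromo enone of the o-quinone followed by loss of bromide from the enolate (addition–elimination), first at C1 through the C5 carbonyl to give 33 and then at C2 through the C4 carbonyl to give 34; the closest known reaction type is the stepwise replacement of the 4- and 5-halogens of tetrahalo-o-benzoquinones by oxygen and nitrogen nucleophiles. No ring is closed and no stereocentre is formed. The selectivity needed is positional: the first phenoxide must enter at C1 and not at C2, and the substrate secures this because C1 is the β-carbon of an enone whose α-carbon (C6) carries only hydrogen, whereas C2 is the β-carbon of an enol ether (the C3 benzyloxy group donates into C3=C2) and is flanked by two substituents. The bulkier phenoxide of 11 is therefore given the open, more electrophilic C1 and is added slowly as the limiting reagent to an excess of cold 32, so that 33 is not exposed to unreacted phenoxide. Once the aryloxy group sits on C1 the C5 enone is a vinylogous ester, which should slow both a second attack at C1 (aryloxy exchange) and oxidation of the next phenoxide, and leaves bromide at C2 as the only good leaving group for the slimmer phenoxide of 25, whose oxygen is flanked by two ring hydrogens. Single-electron transfer from the electron-rich phenoxides to the quinone is the competing pathway; low temperature, the tightly paired sodium counter-ion in THF and exclusion of light and air are chosen to favour the two-electron addition. Quenching with acetic acid before warming should protect the product quinone from further phenoxide attack.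

Step 21
Reactants: 34 hexamer o-quinone with fourteen benzyl ethers
Product: 36 target hexamer (CNP0114537.0), via tetradecabenzyl catechol 35 (not isolated)
Conditions: H2 (3 bar), Pd/C (10 wt %), THF–MeOH, rt; filtration and concentration under argon, Sephadex LH-20
Reagents that add atoms: none
Why: Catalytic hydrogenation; the quinone should be reduced at once to catechol 35, after which the fourteen benzyl ethers are removed by hydrogenolysis, while diaryl ethers and the benzene rings are not reduced under these conditions, so no separate dithionite step is needed.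

## Compound list

1 | 2,4,6-trihydroxybenzaldehyde | O=Cc1c(O)cc(O)cc1O | starting material
2 | benzyl bromide | BrCc1ccccc1 | starting material
3 | 2,4,6-tris(benzyloxy)benzaldehyde | O=Cc1c(OCc9ccccc9)cc(OCc9ccccc9)cc1OCc9ccccc9 | intermediate
4 | 2,4,6-tris(benzyloxy)phenyl formate | O=COc1c(OCc9ccccc9)cc(OCc9ccccc9)cc1OCc9ccccc9 | intermediate (not isolated)
5 | 2,4,6-tris(benzyloxy)phenol | Oc1c(OCc9ccccc9)cc(OCc9ccccc9)cc1OCc9ccccc9 | intermediate
6 | 4-bromo-2,6-difluorobenzaldehyde | O=Cc1c(F)cc(Br)cc1F | starting material
7 | benzyl alcohol | OCc1ccccc1 | starting material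
8 | 2,6-bis(benzyloxy)-4-bromobenzaldehyde | O=Cc1c(OCc9ccccc9)cc(Br)cc1OCc9ccccc9 | intermediate
9 | 2,6-bis(benzyloxy)-4-[2,4,6-tris(benzyloxy)phenoxy]benzaldehyde | O=Cc1c(OCc9ccccc9)cc(Oc2c(OCc9ccccc9)cc(OCc9ccccc9)cc2OCc9ccccc9)cc1OCc9ccccc9 | intermediate
10 | 2,6-bis(benzyloxy)-4-[2,4,6-tris(benzyloxy)phenoxy]phenyl formate | O=COc1c(OCc9ccccc9)cc(Oc2c(OCc9ccccc9)cc(OCc9ccccc9)cc2OCc9ccccc9)cc1OCc9ccccc9 | intermediate (not isolated)
11 | 2,6-bis(benzyloxy)-4-[2,4,6-tris(benzyloxy)phenoxy]phenol (dimer AB, free B4 hydroxyl) | Oc1c(OCc9ccccc9)cc(Oc2c(OCc9ccccc9)cc(OCc9ccccc9)cc2OCc9ccccc9)cc1OCc9ccccc9 | intermediate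
12 | 3,4,5-trihydroxybenzaldehyde | O=Cc1cc(O)c(O)c(O)c1 | starting material
13 | 3,4,5-tris(benzyloxy)benzaldehyde | O=Cc1cc(OCc9ccccc9)c(OCc9ccccc9)c(OCc9ccccc9)c1 | intermediate
14 | 3,4,5-tris(benzyloxy)phenyl formate | O=COc1cc(OCc9ccccc9)c(OCc9ccccc9)c(OCc9ccccc9)c1 | intermediate (not isolated)
15 | 3,4,5-tris(benzyloxy)phenol | Oc1cc(OCc9ccccc9)c(OCc9ccccc9)c(OCc9ccccc9)c1 | intermediate
16 | 3,4,5-tris(benzyloxy)-2-bromobenzaldehyde | O=Cc1cc(OCc9ccccc9)c(OCc9ccccc9)c(OCc9ccccc9)c1Br | intermediate
17 | 3,4,5-tris(benzyloxy)-2-[3,4,5-tris(benzyloxy)phenoxy]benzaldehyde | O=Cc1cc(OCc9ccccc9)c(OCc9ccccc9)c(OCc9ccccc9)c1Oc2cc(OCc9ccccc9)c(OCc9ccccc9)c(OCc9ccccc9)c2 | intermediate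
18 | 3,4,5-tris(benzyloxy)-2-[3,4,5-tris(benzyloxy)phenoxy]phenyl formate | O=COc1cc(OCc9ccccc9)c(OCc9ccccc9)c(OCc9ccccc9)c1Oc2cc(OCc9ccccc9)c(OCc9ccccc9)c(OCc9ccccc9)c2 | intermediate (not isolated)
19 | 3,4,5-tris(benzyloxy)-2-[3,4,5-tris(benzyloxy)phenoxy]phenol (dimer EF, free E1 hydroxyl) | Oc1cc(OCc9ccccc9)c(OCc9ccccc9)c(OCc9ccccc9)c1Oc2cc(OCc9ccccc9)c(OCc9ccccc9)c(OCc9ccccc9)c2 | intermediate
20 | 4-bromo-3,5-dimethoxybenzaldehyde | O=Cc1cc(OC)c(Br)c(OC)c1 | starting material
21 | 4-bromo-3,5-dihydroxybenzaldehyde | O=Cc1cc(O)c(Br)c(O)c1 | intermediate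
22 | 3,5-bis(benzyloxy)-4-bromobenzaldehyde | O=Cc1cc(OCc9ccccc9)c(Br)c(OCc9ccccc9)c1 | intermediate
23 | 3,5-bis(benzyloxy)-4-{3,4,5-tris(benzyloxy)-2-[3,4,5-tris(benzyloxy)phenoxy]phenoxy}benzaldehyde | O=Cc1cc(OCc9ccccc9)c(Oc2cc(OCc9ccccc9)c(OCc9ccccc9)c(OCc9ccccc9)c2Oc3cc(OCc9ccccc9)c(OCc9ccccc9)c(OCc9ccccc9)c3)c(OCc9ccccc9)c1 | intermediate
24 | 3,5-bis(benzyloxy)-4-{3,4,5-tris(benzyloxy)-2-[3,4,5-tris(benzyloxy)phenoxy]phenoxy}phenyl formate | O=COc1cc(OCc9ccccc9)c(Oc2cc(OCc9ccccc9)c(OCc9ccccc9)c(OCc9ccccc9)c2Oc3cc(OCc9ccccc9)c(OCc9ccccc9)c(OCc9ccccc9)c3)c(OCc9ccccc9)c1 | intermediate (not isolated)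
25 | 3,5-bis(benzyloxy)-4-{3,4,5-tris(benzyloxy)-2-[3,4,5-tris(benzyloxy)phenoxy]phenoxy}phenol (trimer DEF, free D1 hydroxyl) | Oc1cc(OCc9ccccc9)c(Oc2cc(OCc9ccccc9)c(OCc9ccccc9)c(OCc9ccccc9)c2Oc3cc(OCc9ccccc9)c(OCc9ccccc9)c(OCc9ccccc9)c3)c(OCc9ccccc9)c1 | intermediate
26 | 4,5-dibromobenzene-1,2-diol | Oc1cc(Br)c(Br)cc1O | starting material
27 | 1,2-dibromo-4,5-bis(methoxymethoxy)benzene | COCOc1cc(Br)c(Br)cc1OCOC | intermediate
28 | lithium [2,3-dibromo-5,6-bis(methoxymethoxy)phenyl]tri(propan-2-yloxy)borate | [Li+].COCOc1cc(Br)c(Br)c([B-](OC(C)C)(OC(C)C)OC(C)C)c1OCOC | intermediate (not isolated)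
29 | 2,3-dibromo-5,6-bis(methoxymethoxy)phenol | COCOc1cc(Br)c(Br)c(O)c1OCOC | intermediate
30 | 3-(benzyloxy)-1,2-dibromo-4,5-bis(methoxymethoxy)benzene | COCOc1cc(Br)c(Br)c(OCc9ccccc9)c1OCOC | intermediate
31 | 3-(benzyloxy)-4,5-dibromobenzene-1,2-diol | Oc1cc(Br)c(Br)c(OCc9ccccc9)c1O | intermediate
32 | 3-(benzyloxy)-4,5-dibromocyclohexa-3,5-diene-1,2-dione | O=C1C=C(Br)C(Br)=C(OCc9ccccc9)C1=O | intermediate
33 | 3-(benzyloxy)-4-bromo-5-{2,6-bis(benzyloxy)-4-[2,4,6-tris(benzyloxy)phenoxy]phenoxy}cyclohexa-3,5-diene-1,2-dione | O=C1C=C(Oc2c(OCc9ccccc9)cc(Oc3c(OCc9ccccc9)cc(OCc9ccccc9)cc3OCc9ccccc9)cc2OCc9ccccc9)C(Br)=C(OCc9ccccc9)C1=O | intermediate (not isolated)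
34 | hexamer with ring C as C4,C5 o-quinone, AB oxygen on C1, DEF oxygen on C2, fourteen benzyl ethers | O=C1C=C(Oc2c(OCc9ccccc9)cc(Oc3c(OCc9ccccc9)cc(OCc9ccccc9)cc3OCc9ccccc9)cc2OCc9ccccc9)C(Oc3cc(OCc9ccccc9)c(Oc4cc(OCc9ccccc9)c(OCc9ccccc9)c(OCc9ccccc9)c4Oc4cc(OCc9ccccc9)c(OCc9ccccc9)c(OCc9ccccc9)c4)c(OCc9ccccc9)c3)=C(OCc9ccccc9)C1=O | intermediate
35 | hexamer with ring C as C4,C5-catechol and fourteen benzyl ethers | Oc1cc(Oc2c(OCc9ccccc9)cc(Oc3c(OCc9ccccc9)cc(OCc9ccccc9)cc3OCc9ccccc9)cc2OCc9ccccc9)c(Oc3cc(OCc9ccccc9)c(Oc4cc(OCc9ccccc9)c(OCc9ccccc9)c(OCc9ccccc9)c4Oc4cc(OCc9ccccc9)c(OCc9ccccc9)c(OCc9ccccc9)c4)c(OCc9ccccc9)c3)c(OCc9ccccc9)c1O | intermediate (not isolated)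
36 | CNP0114537.0, free hexamer with sixteen hydroxyls | Oc1cc(O)c(Oc2cc(O)c(Oc3cc(O)c(O)c(O)c3Oc3cc(O)c(Oc4cc(O)c(O)c(O)c4Oc4cc(O)c(O)c(O)c4)c(O)c3)c(O)c2)c(O)c1 | target

## Step count and least certain steps

Total: 21 steps. Longest linear sequence: 8 steps (6, 7 or 8, 9, 10, 13, 14, 20, 21). The other branches take 6 steps (1, 2, 4, 5, 20, 21) and 7 steps (15 to 21).

Step 20 (key step, new method). Most likely failure: electron transfer from the phenoxide of 11, a 2,6-dialkoxy-4-aryloxyphenoxide, to the quinone, leading to oxidative consumption of 11 and reduction of 32 in place of C–O bond formation. Second in likelihood is loss of positional control, either by exchange of the first aryloxy group at C1 during the second addition or by conjugate addition at the unsubstituted C6. Fallback, using only known ether couplings and Baeyer–Villiger oxidations, from 25 and 16 and returning at 36: ring C is built in the same way as ring E. Copper-mediated coupling of 25 with 16 (conditions of step 9) should give the tetramer C-to-F aldehyde F1, in which the D1 oxygen sits at position 2 of a 3,4,5-tris(benzyloxy)benzaldehyde. Peracid followed by K2CO3/MeOH should convert it through the aryl formate F2 into the tetramer phenol with free C1 hydroxyl F3. Coupling of F3 with 22 (conditions of step 13) should give the pentamer B-to-F aldehyde F4, and a second oxidation and methanolysis through the formate F5 should give the pentamer phenol with free B1 hydroxyl F6. Ring A is added last as an iodide: 1,3,5-tris(benzyloxy)benzene F7 is iodinated with N-iodosuccinimide to 1,3,5-tris(benzyloxy)-2-iodobenzene F8, which is condensed with F6 under copper catalysis to the hexadecabenzyl ether of the target F9. Hydrogenolysis of F9 (H2, Pd/C) returns to 36.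

Step 16. Most likely failure: loss of LiBr from the aryllithium next to bromine (aryne formation) or bromine migration before the borate traps it, because an ortho-bromoaryllithium is only kinetically stable. Fallback from 26, returning at 29, with no organolithium: monoprotection of 26 (one equivalent of MOMCl) gives 4,5-dibromo-2-(methoxymethoxy)phenol F10. Magnesium-mediated ortho-formylation (MgCl2, Et3N, paraformaldehyde) at its only free ortho position gives 2,3-dibromo-6-hydroxy-5-(methoxymethoxy)benzaldehyde F11. Protection of the remaining hydroxyl gives 5,6-dibromo-2,3-bis(methoxymethoxy)benzaldehyde F12. Baeyer–Villiger oxidation with mCPBA through the aryl formate F13 and methanolysis then give 29.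

Step 13. Most likely failure: slow or incomplete coupling through steric shielding of the bromide of 22 by its two ortho benzyloxy groups, with hydrodebromination of 22 taking over at 120 °C. Fallback from 19 and 22, returning at 23: a change of bond-forming chemistry to palladium-catalysed C–O cross-coupling (Pd(OAc)2, a bulky di-tert-butyl biarylphosphine, K3PO4, toluene, 100 °C). Here the aryl bromide, activated by its para formyl group, adds to zerovalent palladium and the ether is formed by reductive elimination; no new compound is involved.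

Step 3. Most likely failure: attack of benzyl oxide at the formyl group followed by hydride transfer (Tishchenko- or Cannizzaro-type consumption of the aldehyde), and a sluggish second substitution once the first benzyloxy group has entered. Fallback from 6, returning at 8: NaOMe in MeOH displaces both fluorides to give 4-bromo-2,6-dimethoxybenzaldehyde F14, BBr3 gives 4-bromo-2,6-dihydroxybenzaldehyde F15, and benzylation as in step 12 gives 8.

Step 21. Most likely failure: stalling of the hydrogenolysis after partial debenzylation, through adsorption of the growing polyphenol on the catalyst and falling solubility, and air oxidation of the pyrogallol rings during isolation. Fallback from 34, returning at 36: reduction with Na2S2O4 (EtOAc/H2O) and isolation of 35, then Lewis-acid debenzylation with BCl3 and pentamethylbenzene in CH2Cl2 at −78 °C, which needs no heterogeneous catalyst; no new compound is involved.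

## Further compounds

F1 | step 20 | tetramer C-to-F aldehyde: 3,4,5-tris(benzyloxy)-2-(D1-oxy of 25)benzaldehyde | O=Cc1cc(OCc9ccccc9)c(OCc9ccccc9)c(OCc9ccccc9)c1Oc2cc(OCc9ccccc9)c(Oc3cc(OCc9ccccc9)c(OCc9ccccc9)c(OCc9ccccc9)c3Oc4cc(OCc9ccccc9)c(OCc9ccccc9)c(OCc9ccccc9)c4)c(OCc9ccccc9)c2
F2 | step 20 | aryl formate of the tetramer | O=COc1cc(OCc9ccccc9)c(OCc9ccccc9)c(OCc9ccccc9)c1Oc2cc(OCc9ccccc9)c(Oc3cc(OCc9ccccc9)c(OCc9ccccc9)c(OCc9ccccc9)c3Oc4cc(OCc9ccccc9)c(OCc9ccccc9)c(OCc9ccccc9)c4)c(OCc9ccccc9)c2
F3 | step 20 | tetramer C-to-F phenol with free C1 hydroxyl | Oc1cc(OCc9ccccc9)c(OCc9ccccc9)c(OCc9ccccc9)c1Oc2cc(OCc9ccccc9)c(Oc3cc(OCc9ccccc9)c(OCc9ccccc9)c(OCc9ccccc9)c3Oc4cc(OCc9ccccc9)c(OCc9ccccc9)c(OCc9ccccc9)c4)c(OCc9ccccc9)c2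
F4 | step 20 | pentamer B-to-F aldehyde (formyl at B1) | O=Cc1cc(OCc9ccccc9)c(Oc2cc(OCc9ccccc9)c(OCc9ccccc9)c(OCc9ccccc9)c2Oc3cc(OCc9ccccc9)c(Oc4cc(OCc9ccccc9)c(OCc9ccccc9)c(OCc9ccccc9)c4Oc5cc(OCc9ccccc9)c(OCc9ccccc9)c(OCc9ccccc9)c5)c(OCc9ccccc9)c3)c(OCc9ccccc9)c1
F5 | step 20 | aryl formate of the pentamer | O=COc1cc(OCc9ccccc9)c(Oc2cc(OCc9ccccc9)c(OCc9ccccc9)c(OCc9ccccc9)c2Oc3cc(OCc9ccccc9)c(Oc4cc(OCc9ccccc9)c(OCc9ccccc9)c(OCc9ccccc9)c4Oc5cc(OCc9ccccc9)c(OCc9ccccc9)c(OCc9ccccc9)c5)c(OCc9ccccc9)c3)c(OCc9ccccc9)c1
F6 | step 20 | pentamer B-to-F phenol with free B1 hydroxyl | Oc1cc(OCc9ccccc9)c(Oc2cc(OCc9ccccc9)c(OCc9ccccc9)c(OCc9ccccc9)c2Oc3cc(OCc9ccccc9)c(Oc4cc(OCc9ccccc9)c(OCc9ccccc9)c(OCc9ccccc9)c4Oc5cc(OCc9ccccc9)c(OCc9ccccc9)c(OCc9ccccc9)c5)c(OCc9ccccc9)c3)c(OCc9ccccc9)c1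
F7 | step 20 | 1,3,5-tris(benzyloxy)benzene | c1c(OCc9ccccc9)cc(OCc9ccccc9)cc1OCc9ccccc9
F8 | step 20 | 1,3,5-tris(benzyloxy)-2-iodobenzene | Ic1c(OCc9ccccc9)cc(OCc9ccccc9)cc1OCc9ccccc9
F9 | step 20 | hexadecabenzyl ether of the target | c9ccccc9COc1cc(OCc9ccccc9)c(Oc2cc(OCc9ccccc9)c(Oc3cc(OCc9ccccc9)c(OCc9ccccc9)c(OCc9ccccc9)c3Oc3cc(OCc9ccccc9)c(Oc4cc(OCc9ccccc9)c(OCc9ccccc9)c(OCc9ccccc9)c4Oc4cc(OCc9ccccc9)c(OCc9ccccc9)c(OCc9ccccc9)c4)c(OCc9ccccc9)c3)c(OCc9ccccc9)c2)c(OCc9ccccc9)c1
F10 | step 16 | 4,5-dibromo-2-(methoxymethoxy)phenol | COCOc1cc(Br)c(Br)cc1O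
F11 | step 16 | 2,3-dibromo-6-hydroxy-5-(methoxymethoxy)benzaldehyde | O=Cc1c(O)c(OCOC)cc(Br)c1Br
F12 | step 16 | 5,6-dibromo-2,3-bis(methoxymethoxy)benzaldehyde | O=Cc1c(OCOC)c(OCOC)cc(Br)c1Br
F13 | step 16 | 2,3-dibromo-5,6-bis(methoxymethoxy)phenyl formate | O=COc1c(OCOC)c(OCOC)cc(Br)c1Br
F0 | step 13 | none | none
F14 | step 3 | 4-bromo-2,6-dimethoxybenzaldehyde | O=Cc1c(OC)cc(Br)cc1OC
F15 | step 3 | 4-bromo-2,6-dihydroxybenzaldehyde | O=Cc1c(O)cc(Br)cc1O
F0 | step 21 | none | none
A1 | alternative 1 | trimer ABC hydroquinone with free C2 and C5 hydroxyls and benzyl ethers at C3 and C4 | c9ccccc9COc1cc(OCc9ccccc9)c(Oc2cc(OCc9ccccc9)c(Oc3cc(O)c(OCc9ccccc9)c(OCc9ccccc9)c3O)c(OCc9ccccc9)c2)c(OCc9ccccc9)c1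
A2 | alternative 1 | dibenzyl squarate, 3,4-bis(benzyloxy)cyclobut-3-ene-1,2-dione | O=C1C(=O)C(OCc2ccccc2)=C1OCc1ccccc1
A3 | alternative 1 | tributyl(1-{2,6-bis(benzyloxy)-4-[2,4,6-tris(benzyloxy)phenoxy]phenoxy}ethenyl)stannane | C=C(Oc1c(OCc9ccccc9)cc(Oc2c(OCc9ccccc9)cc(OCc9ccccc9)cc2OCc9ccccc9)cc1OCc9ccccc9)[Sn](CCCC)(CCCC)CCCC
A4 | alternative 2 | hexamer with free A2 and A6 hydroxyls and fourteen benzyl ethers | c9ccccc9COc1cc(O)c(Oc2cc(OCc9ccccc9)c(Oc3cc(OCc9ccccc9)c(OCc9ccccc9)c(OCc9ccccc9)c3Oc3cc(OCc9ccccc9)c(Oc4cc(OCc9ccccc9)c(OCc9ccccc9)c(OCc9ccccc9)c4Oc4cc(OCc9ccccc9)c(OCc9ccccc9)c(OCc9ccccc9)c4)c(OCc9ccccc9)c3)c(OCc9ccccc9)c2)c(O)c1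
A5 | alternative 2 | methyl (2E)-3-(benzyloxy)-5-oxo-6-(B1-oxy of the B-to-F pentamer)hex-2-enoate | COC(=O)/C=C(/OCc9ccccc9)CC(=O)COc2cc(OCc9ccccc9)c(Oc3cc(OCc9ccccc9)c(OCc9ccccc9)c(OCc9ccccc9)c3Oc3cc(OCc9ccccc9)c(Oc4cc(OCc9ccccc9)c(OCc9ccccc9)c(OCc9ccccc9)c4Oc4cc(OCc9ccccc9)c(OCc9ccccc9)c(OCc9ccccc9)c4)c(OCc9ccccc9)c3)c(OCc9ccccc9)c2
A6 | alternative 3 | cyclopentadienyl ruthenium hexafluorophosphate complex, bound at ring E, of the hexamer with methyl ethers at E3 to E5 and thirteen benzyl ethers | c9ccccc9COc1cc(OCc9ccccc9)c(Oc2cc(OCc9ccccc9)c(Oc3cc(OCc9ccccc9)c(OCc9ccccc9)c(OCc9ccccc9)c3Oc3cc(OCc9ccccc9)c(Oc4cc(OC)c(OC)c(OC)c4Oc4cc(OCc9ccccc9)c(OCc9ccccc9)c(OCc9ccccc9)c4)c(OCc9ccccc9)c3)c(OCc9ccccc9)c2)c(OCc9ccccc9)c1.c1cc[cH-]c1.[Ru+2].F[P-](F)(F)(F)(F)F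
A7 | alternative 3 | cyclopentadienyl ruthenium hexafluorophosphate complex of 4,5-dichloro-1,2,3-trimethoxybenzene | COc1cc(Cl)c(Cl)c(OC)c1OC.[cH-]1cccc1.[Ru+2].F[P-](F)(F)(F)(F)F
A8 | alternative 3 | tetramer ABCD phenol with free D4 hydroxyl and ten benzyl ethers | c9ccccc9COc1cc(OCc9ccccc9)c(Oc2cc(OCc9ccccc9)c(Oc3cc(OCc9ccccc9)c(OCc9ccccc9)c(OCc9ccccc9)c3Oc3cc(OCc9ccccc9)c(O)c(OCc9ccccc9)c3)c(OCc9ccccc9)c2)c(OCc9ccccc9)c1
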